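The route rests on cutting the C2′–C3′ single bond of the 5-acetoxy-4-methylpent-3-enyl chain on C3 of the furanone ring, where an sp3 methylene meets the vinylic CH of the E-trisubstituted olefin. A nickel-electrocatalytic decarboxylative alkenylation joins the two halves last: the propanoic acid on C3 of the otherwise complete (S)-butenolide is activated in the flask as its N-hydroxyphthalimide ester, loses CO2 to a primary radical and couples with (E)-3-iodo-2-methylallyl acetate with retention of geometry. The exploited feature is this alkyl–alkenyl junction two carbons from the ring; the carboxyl is a traceless handle, and the precursor butenolide acid comes from epichlorohydrin by carboalumination, esterification and ring-closing metathesis.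

Key step: step 11

Assumption: 2-(trimethylsilyl)ethyl acetate (12) is bought as such; the other starting materials are common catalogue compounds.

Step 1
Reactants: 1 (S)-epichlorohydrin; 2 ethynyltrimethylsilane
Product: 4 (2S)-1-chloro-5-(trimethylsilyl)pent-4-yn-2-ol, via lithium (trimethylsilyl)acetylide 3 (not isolated)
Conditions: 2, n-BuLi, THF, −78 °C; BF3·OEt2; then 1, −78 °C; aq. NH4Cl
Reagents that add atoms: none
Why: Yamaguchi–Hirao alkynylation, in which the BF3-activated epoxide is opened by the acetylide at its unsubstituted carbon (SN2), so the carbinol carbon of 1 is carried over unchanged as the (S)-alcohol.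

Step 2
Reactants: 4 (2S)-1-chloro-5-(trimethylsilyl)pent-4-yn-2-ol
Product: 7 (3S)-hex-1-en-5-yn-3-ol, via epoxide 5 (not isolated), via silylated enynol 6 (not isolated)
Conditions: Me3S+ I− (4 equiv), n-BuLi (3.8 equiv), THF, −20 °C to rt; then MeOH, K2CO3, rt
Reagents that add atoms: trimethylsulfonium iodide, C[S+](C)C.[I-]
Why: Excess dimethylsulfonium methylide should close the chlorohydrin to epoxide 5, open it at the terminal carbon and eliminate dimethyl sulfide (Corey–Chaykovsky-type one-carbon homologation of an epoxide to an allylic alcohol) without touching the carbinol centre, after which methanolysis removes the alkynyl silyl group.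

Step 3
Reactants: 7 (3S)-hex-1-en-5-yn-3-ol
Product: 10 (2E,5S)-3-methylhepta-2,6-diene-1,5-diol, via alkenylalane 8 (not isolated), via lithium alanate 9 (not isolated)
Conditions: Me3Al (3 equiv), Cp2ZrCl2 (0.3 equiv), CH2Cl2, 0 °C to rt; volatiles removed; n-BuLi (1.1 equiv), THF, −78 °C; (CH2O)n, to rt; aq. potassium sodium tartrate
Reagents that add atoms: trimethylaluminium, C[Al](C)C; formaldehyde (as paraformaldehyde), C=O
Why: Negishi zirconium-catalysed carboalumination adds methyl and aluminium syn across the terminal alkyne (methyl to the internal carbon), and the derived alanate should transfer the alkenyl group to formaldehyde with retention, which fixes the E olefin while the carbinol centre sits as an aluminium alkoxide.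

Step 4
Reactants: 10 (2E,5S)-3-methylhepta-2,6-diene-1,5-diol
Product: 11 (2E,5S)-5-hydroxy-3-methylhepta-2,6-dien-1-yl acetate
Conditions: AcCl (1.05 equiv), 2,4,6-collidine, CH2Cl2, −78 °C
Reagents that add atoms: acetyl chloride, CC(=O)Cl
Why: Kinetically controlled acylation with acetyl chloride and collidine at low temperature should take the unhindered primary allylic hydroxyl and leave the secondary one free.

Step 5
Reactants: 12 2-(trimethylsilyl)ethyl acetate; 13 2-(bromomethyl)prop-2-enoic acid
Product: 15 2-methylidene-5-oxo-5-[2-(trimethylsilyl)ethoxy]pentanoic acid, via lithium enolate 14 (not isolated)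
Conditions: 12 (2.2 equiv), LDA (LiN(iPr)2, 2.2 equiv), THF, −78 °C; then 13, −78 to −20 °C; aq. citric acid
Reagents that add atoms: none
Why: Ester enolate alkylation, in which one equivalent of enolate deprotonates the acid and the second displaces the activated allylic bromide (SN2 and SN2′ lead to the same product), leaving the conjugated acid free and the saturated carboxyl masked.

Step 6
Reactants: 11 (2E,5S)-5-hydroxy-3-methylhepta-2,6-dien-1-yl acetate; 15 2-methylidene-5-oxo-5-[2-(trimethylsilyl)ethoxy]pentanoic acid
Product: 16 1-[(3S,5E)-7-(acetyloxy)-5-methylhepta-1,5-dien-3-yl] 5-[2-(trimethylsilyl)ethyl] 2-methylidenepentanedioate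
Conditions: DIC, DMAP (0.2 equiv), CH2Cl2, 0 °C to rt
Reagents that add atoms: none
Why: Steglich esterification acylates the secondary allylic alcohol with the carbodiimide-activated acrylic acid, and the configuration is kept because the C–O bond of the carbinol is not broken.

Step 7
Reactants: 16 the diene diester
Product: 17 4-({[(3S,5E)-7-(acetyloxy)-5-methylhepta-1,5-dien-3-yl]oxy}carbonyl)pent-4-enoic acid
Conditions: Bu4NF (1.5 equiv), THF, 0 °C; aq. KHSO4
Reagents that add atoms: none
Why: Fluoride attacks silicon and the 2-(trimethylsilyl)ethyl ester fragments to ethene and the carboxylate (β-elimination), which should spare the acetate and acrylate esters; the step is placed before the butenolide with its acidic C5–H exists.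

Step 8
Reactants: 17 the diene acid
Product: 18 3-[(5S)-5-[(2E)-4-(acetyloxy)-2-methylbut-2-en-1-yl]-2-oxo-2,5-dihydrofuran-3-yl]propanoic acid
Conditions: second-generation Grubbs catalyst (H2IMes)(PCy3)Cl2Ru=CHPh (5 mol%), CH2Cl2 (5 mM), 40 °C
Reagents that add atoms: none
Why: Ring-closing metathesis, in which the ruthenium carbene loads on the vinyl group and closes onto the 1,1-disubstituted acrylate to the five-membered butenolide with loss of ethene; the trisubstituted side-chain olefin is too hindered to compete and the stereocentre is not involved.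

Step 9
Reactants: 19 prop-2-yn-1-ol
Product: 21 (2E)-3-iodo-2-methylprop-2-en-1-ol, via alkenylalane 20 (not isolated)
Conditions: Me3Al (3 equiv), Cp2ZrCl2 (0.25 equiv), CH2Cl2, 0 °C to rt; then I2, THF, −30 to 0 °C; aq. potassium sodium tartrate, Na2S2O3
Reagents that add atoms: trimethylaluminium, C[Al](C)C; iodine, [I][I]
Why: Negishi zirconium-catalysed syn-methylalumination of the alkyne followed by iodinolysis of the C–Al bond with retention should give the E alkenyl iodide.

Step 10
Reactants: 21 (2E)-3-iodo-2-methylprop-2-en-1-ol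
Product: 22 (2E)-3-iodo-2-methylprop-2-en-1-yl acetate
Conditions: Ac2O, pyridine, DMAP (cat.), CH2Cl2, 0 °C to rt
Reagents that add atoms: acetic anhydride, CC(=O)OC(C)=O
Why: Standard nucleophile-catalysed acylation of the primary alcohol, which leaves the alkenyl iodide untouched.

Step 11
Reactants: 18 the butenolide propanoic acid; 22 (2E)-3-iodo-2-methylprop-2-en-1-yl acetate
Product: 24 (5S)-5-[(2E)-4-(acetyloxy)-2-methylbut-2-en-1-yl]-3-[(3E)-5-(acetyloxy)-4-methylpent-3-en-1-yl]furan-2(5H)-one, via phthalimide ester 23 (not isolated)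
Conditions: N-hydroxyphthalimide, DIC, DMAP (cat.), THF, rt; then 22 (1.5 equiv), NiCl2·6H2O (10 mol%), 2,2′-bipyridine (10 mol%), AgNO3 (0.3 equiv), LiCl, DMF, Mg anode, carbon-foam cathode, constant current, rt
Reagents that add atoms: none
Why: Carbodiimide coupling gives ester 23; cathodically generated low-valent nickel (bipyridine) then inserts into the C–I bond of 22 with retention, while single-electron reduction of 23 expels phthalimide anion and CO2 to leave a primary radical on the carbon that carried the carboxyl, which the alkenylnickel captures before reductive elimination from trivalent nickel forms the C(sp3)–C(sp2) bond, the magnesium anode supplying the electrons. The closest known reaction type is the nickel-electrocatalytic decarboxylative alkenylation of N-hydroxyphthalimide esters with alkenyl iodides at silver-coated cathodes. No ring is closed and no stereocentre is made: the E geometry is inherited from 22, and C5 of the furanone is not touched because the medium is never basic. The step needs C–I insertion to outrun ionisation of the two allylic acetates and radical capture by nickel to outrun addition to the butenolide; the fast sp2 C–I insertion at room temperature, the hindered trisubstituted allyl systems and the poor acceptor quality of the α,β-disubstituted lactone should secure this.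

Compound list
1 | (2S)-2-(chloromethyl)oxirane, (S)-epichlorohydrin | ClC[C@@H]1CO1 | starting material
2 | ethynyltrimethylsilane | C#C[Si](C)(C)C | starting material
3 | lithium (trimethylsilyl)acetylide | [Li]C#C[Si](C)(C)C | intermediate
4 | (2S)-1-chloro-5-(trimethylsilyl)pent-4-yn-2-ol | C[Si](C)(C)C#CC[C@H](O)CCl | intermediate
5 | (2S)-2-[3-(trimethylsilyl)prop-2-yn-1-yl]oxirane | C[Si](C)(C)C#CC[C@H]1CO1 | intermediate
6 | (3S)-6-(trimethylsilyl)hex-1-en-5-yn-3-ol | C[Si](C)(C)C#CC[C@H](O)C=C | intermediate
7 | (3S)-hex-1-en-5-yn-3-ol | C#CC[C@H](O)C=C | intermediate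
8 | dimethyl[(1E,4S)-4-[(dimethylalumanyl)oxy]-2-methylhexa-1,5-dien-1-yl]alumane | C[Al](C)/C=C(\C)C[C@H](O[Al](C)C)C=C | intermediate
9 | lithium butyl(dimethyl)alanate of 8 (butyl added to the alkenyl-bearing aluminium) | [Li+].CCCC[Al-](C)(C)/C=C(\C)C[C@H](O[Al](C)C)C=C | intermediate
10 | (2E,5S)-3-methylhepta-2,6-diene-1,5-diol | OC/C=C(\C)C[C@H](O)C=C | intermediate
11 | (2E,5S)-5-hydroxy-3-methylhepta-2,6-dien-1-yl acetate | CC(=O)OC/C=C(\C)C[C@H](O)C=C | intermediate
12 | 2-(trimethylsilyl)ethyl acetate | CC(=O)OCC[Si](C)(C)C | starting material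
13 | 2-(bromomethyl)prop-2-enoic acid | C=C(CBr)C(=O)O | starting material
14 | lithium 1-[2-(trimethylsilyl)ethoxy]ethen-1-olate (enolate of 12) | [Li]OC(=C)OCC[Si](C)(C)C | intermediate
15 | 2-methylidene-5-oxo-5-[2-(trimethylsilyl)ethoxy]pentanoic acid | C=C(CCC(=O)OCC[Si](C)(C)C)C(=O)O | intermediate
16 | 1-[(3S,5E)-7-(acetyloxy)-5-methylhepta-1,5-dien-3-yl] 5-[2-(trimethylsilyl)ethyl] 2-methylidenepentanedioate | CC(=O)OC/C=C(\C)C[C@H](OC(=O)C(=C)CCC(=O)OCC[Si](C)(C)C)C=C | intermediate
17 | 4-({[(3S,5E)-7-(acetyloxy)-5-methylhepta-1,5-dien-3-yl]oxy}carbonyl)pent-4-enoic acid | CC(=O)OC/C=C(\C)C[C@H](OC(=O)C(=C)CCC(=O)O)C=C | intermediate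
18 | 3-[(5S)-5-[(2E)-4-(acetyloxy)-2-methylbut-2-en-1-yl]-2-oxo-2,5-dihydrofuran-3-yl]propanoic acid | CC(=O)OC/C=C(\C)C[C@H]1C=C(CCC(=O)O)C(=O)O1 | intermediate
19 | prop-2-yn-1-ol | C#CCO | starting material
20 | dimethyl[(1E)-3-[(dimethylalumanyl)oxy]-2-methylprop-1-en-1-yl]alumane | C[Al](C)/C=C(\C)CO[Al](C)C | intermediate
21 | (2E)-3-iodo-2-methylprop-2-en-1-ol | I/C=C(\C)CO | intermediate
22 | (2E)-3-iodo-2-methylprop-2-en-1-yl acetate | I/C=C(\C)COC(C)=O | intermediate
23 | 1,3-dioxo-1,3-dihydro-2H-isoindol-2-yl 3-[(5S)-5-[(2E)-4-(acetyloxy)-2-methylbut-2-en-1-yl]-2-oxo-2,5-dihydrofuran-3-yl]propanoate | CC(=O)OC/C=C(\C)C[C@H]1C=C(CCC(=O)ON2C(=O)c3ccccc3C2=O)C(=O)O1 | intermediate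
24 | (5S)-5-[(2E)-4-(acetyloxy)-2-methylbut-2-en-1-yl]-3-[(3E)-5-(acetyloxy)-4-methylpent-3-en-1-yl]furan-2(5H)-one | CC(=O)OC/C=C(\C)C[C@H]1C=C(CC/C=C(\C)COC(C)=O)C(=O)O1 | target

Total step count: 11. Longest linear sequence: 8 steps (1, 2, 3, 4, 6, 7, 8, 11).

Steps most likely to fail

Step 11. Low-valent nickel may ionise the allylic acetates, or the primary radical may be reduced or add to the lactone before nickel captures it, so that decarboxylated or allyl-scrambled material forms. The fallback replaces the electroreductive union of two electrophiles by a polar organozinc coupling; it sets out from 21 and 18 and comes back at 24. Alcohol 21 is silylated (TBSCl, imidazole) to tert-butyl{[(2E)-3-iodo-2-methylprop-2-en-1-yl]oxy}dimethylsilane F1. Iodine–lithium exchange (t-BuLi, Et2O, −78 °C) gives [(1E)-3-{[tert-butyl(dimethyl)silyl]oxy}-2-methylprop-1-en-1-yl]lithium F2, and ZnCl2 turns it into the alkenylzinc chloride F3. Ester 23 is made from 18 as in step 11, isolated, and coupled with F3 under Ni(acac)2/2,2′-bipyridine in THF–DMF at rt (decarboxylative Negishi-type alkenylation) to the silyl ether F4. HF·pyridine frees the alcohol F5, and Ac2O/pyridine gives 24.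

Step 5. The poorly soluble lithium carboxylate of 13 may react slowly, so that base-induced polymerisation of the bromomethylacrylate or a second alkylation takes over. The fallback is a regioselective alcoholysis of a cyclic anhydride; it starts outside the route from purchased 2-methylidenepentanedioic acid (in place of 12 and 13) and comes back at 15. The diacid is dehydrated (AcCl, reflux) to 3-methylideneoxane-2,6-dione F6. 2-(Trimethylsilyl)ethanol with catalytic DMAP in CH2Cl2 should open it at the more electrophilic non-conjugated carbonyl, giving 15.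

Step 3. Transfer of the alkenyl group from aluminium to formaldehyde may be incomplete, and protonolysis of the C–Al bond would then leave the methylated diene without the hydroxymethyl carbon. The fallback is a hydroxyl-directed trans-hydroalumination, iodination and methylation; it sets out from 7 and comes back at 10. Double deprotonation of 7 (n-BuLi, 2.2 equiv) and paraformaldehyde give (5S)-hept-6-en-2-yne-1,5-diol F7. NaAlH2(OCH2CH2OMe)2 in THF followed by I2 delivers hydride to C2 and iodine to C3 in an anti sense, giving (2Z,5S)-3-iodohepta-2,6-diene-1,5-diol F8. Me2CuLi (from CuI and MeLi) replaces iodine by methyl with retention and gives 10.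

Further compounds
F1 | step 11 | tert-butyl{[(2E)-3-iodo-2-methylprop-2-en-1-yl]oxy}dimethylsilane | I/C=C(\C)CO[Si](C)(C)C(C)(C)C
F2 | step 11 | [(1E)-3-{[tert-butyl(dimethyl)silyl]oxy}-2-methylprop-1-en-1-yl]lithium | [Li]/C=C(\C)CO[Si](C)(C)C(C)(C)C
F3 | step 11 | chloro[(1E)-3-{[tert-butyl(dimethyl)silyl]oxy}-2-methylprop-1-en-1-yl]zinc | Cl[Zn]/C=C(\C)CO[Si](C)(C)C(C)(C)C
F4 | step 11 | (2E)-4-[(2S)-4-[(3E)-5-{[tert-butyl(dimethyl)silyl]oxy}-4-methylpent-3-en-1-yl]-5-oxo-2,5-dihydrofuran-2-yl]-3-methylbut-2-en-1-yl acetate | CC(=O)OC/C=C(\C)C[C@H]1C=C(CC/C=C(\C)CO[Si](C)(C)C(C)(C)C)C(=O)O1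
F5 | step 11 | (2E)-4-[(2S)-4-[(3E)-5-hydroxy-4-methylpent-3-en-1-yl]-5-oxo-2,5-dihydrofuran-2-yl]-3-methylbut-2-en-1-yl acetate | CC(=O)OC/C=C(\C)C[C@H]1C=C(CC/C=C(\C)CO)C(=O)O1
F6 | step 5 | 3-methylideneoxane-2,6-dione | C=C1CCC(=O)OC1=O
F7 | step 3 | (5S)-hept-6-en-2-yne-1,5-diol | OCC#CC[C@H](O)C=C
F8 | step 3 | (2Z,5S)-3-iodohepta-2,6-diene-1,5-diol | OC/C=C(\I)C[C@H](O)C=C
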